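The route rests on cutting the unbranched pentacosyl chain at its C12–C13 bond (numbered from the ester oxygen), a plain CH2–CH2 link remote from the ester carbonyl and the 4-hydroxyphenyl ring. Because the chain is a bare polymethylene without branch or stereocentre, carbons C13–C25 map onto tridec-1-ene and C1–C12 onto 12-bromododecan-1-ol, esterified beforehand with phloretic acid. The key step, a one-pot anti-Markovnikov hydroboration and palladium-catalysed alkyl–alkyl Suzuki–Miyaura coupling, turns the terminal alkene carbon into C13 and joins it to the bromine-bearing C12, so the complete target should emerge directly from the unprotected bromo ester.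

Key step: step 2

Remark on the chemistry: 9-BBN is drawn as its monomer although it is supplied as the dimer or as a THF solution. The hydroboration and the coupling are run in one flask and counted as one step.

Step 1
Reactants: 1 3-(4-hydroxyphenyl)propanoic acid (phloretic acid); 2 12-bromododecan-1-ol
Product: 3 12-bromododecyl 3-(4-hydroxyphenyl)propanoate
Conditions: p-TsOH·H2O (5 mol%), toluene, reflux, Dean–Stark; aq. NaHCO3 wash
Reagents that add atoms: none
Why: Fischer esterification driven by azeotropic removal of water should acylate only the primary alcohol, because the phenolic OH is too weakly nucleophilic to be esterified under acid catalysis and the primary bromide is inert to TsOH.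

Step 2
Reactants: 3 12-bromododecyl 3-(4-hydroxyphenyl)propanoate; 4 tridec-1-ene; 5 9-borabicyclo[3.3.1]nonane (9-BBN)
Product: 7 pentacosyl 3-(4-hydroxyphenyl)propanoate, via B-tridecyl-9-BBN 6 (not isolated)
Conditions: 4 (1.6 equiv), 5 (0.5 M in THF, 1.5 equiv), THF, 0 °C to rt; then 3, Pd(OAc)2 (4 mol%), PCy3 (8 mol%), K3PO4·H2O (2.5 equiv), THF, rt; aq. NH4Cl
Reagents that add atoms: none
Why: 9-BBN should add to the terminal alkene of 4 with essentially complete anti-Markovnikov regioselectivity (steric control by the bicyclic borane), so boron sits on the carbon that becomes C13 and no branched chain isomer can arise. Pd(0)/PCy3 then undergoes SN2-type oxidative addition into the primary C–Br bond of 3, the base-activated borate transfers its primary tridecyl group in preference to the secondary bicyclic B–C bonds, and reductive elimination forms the C12–C13 bond. The closest known reaction type is the B-alkyl Suzuki–Miyaura coupling of unactivated primary alkyl bromides bearing β-hydrogens, in which the bulky, electron-rich PCy3 lets transmetalation and reductive elimination outrun β-hydride elimination at room temperature. No ring is closed and no stereocentre is created. The selectivity needed is chemoselectivity: the ester should survive the mild hydrated phosphate base at room temperature, a slight excess of alkene leaves no B–H to react with the phenol, and the phenol, at most partly deprotonated by heterogeneous K3PO4 in THF, is a poor nucleophile towards the bromide under these conditions, so C–C coupling is expected to outcompete O-alkylation.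

Compound list
1 | 3-(4-hydroxyphenyl)propanoic acid (phloretic acid) | OC(=O)CCc1ccc(O)cc1 | starting material
2 | 12-bromododecan-1-ol | OCCCCCCCCCCCCBr | starting material
3 | 12-bromododecyl 3-(4-hydroxyphenyl)propanoate | BrCCCCCCCCCCCCOC(=O)CCc1ccc(O)cc1 | intermediate
4 | tridec-1-ene | C=CCCCCCCCCCCC | starting material
5 | 9-borabicyclo[3.3.1]nonane (9-BBN) | B1C2CCCC1CCC2 | starting material
6 | 9-tridecyl-9-borabicyclo[3.3.1]nonane (B-tridecyl-9-BBN) | CCCCCCCCCCCCCB1C2CCCC1CCC2 | intermediate
7 | pentacosyl 3-(4-hydroxyphenyl)propanoate | CCCCCCCCCCCCCCCCCCCCCCCCCOC(=O)CCc1ccc(O)cc1 | target

Total step count: 2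
Longest linear sequence: 2

Steps most likely to fail (the route has only two steps, so step 2 is listed for two independent failure processes, followed by step 1):

1. Step 2, loss of the bromide through phenoxide chemistry. Under the phosphate base the partly formed phenoxide may be O-alkylated by the primary bromide (intermolecular oligomerisation) faster than the coupling turns over. The fallback avoids base and alkyl halide altogether by cross-metathesis and hydrogenation. It sets out from 1 and comes back to the route at 7. Acid 1 would be esterified (p-TsOH, toluene, Dean–Stark) with tridec-12-en-1-ol (OCCCCCCCCCCCC=C) to give tridec-12-en-1-yl 3-(4-hydroxyphenyl)propanoate F1. Cross-metathesis of F1 with an excess of tetradec-1-ene (C=CCCCCCCCCCCCC) under the Grubbs second-generation catalyst in CH2Cl2 at 40 °C should form the C12=C13 bond and give pentacos-12-en-1-yl 3-(4-hydroxyphenyl)propanoate F2 as an E/Z mixture (E isomer drawn). The polar product should be separable from the hydrocarbon homodimer. Hydrogenation of both isomers (H2, Pd/C, EtOAc) would then converge on 7.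

2. Step 2, β-hydride elimination or protodehalogenation at the alkylpalladium stage. If transmetalation from the bulky B-alkyl-9-BBN is slow, the alkylpalladium bromide may collapse to the dodec-11-enyl or dodecyl ester instead of coupling. The fallback changes both metal and nucleophile to a copper-catalysed Grignard alkylation on the protected phenol. It sets out from 3 and comes back to the route at 7. Phenol 3 would be silylated with TBSCl (CC(C)(C)[Si](C)(C)Cl) and imidazole in DMF to give 12-bromododecyl 3-[4-(tert-butyldimethylsilyloxy)phenyl]propanoate F3. Tridecylmagnesium bromide F4, made from 1-bromotridecane (CCCCCCCCCCCCCBr) and Mg in THF, would be added slowly to F3 with Li2CuCl4 (3 mol%) and NMP in THF at 0 °C. In this Kochi-type coupling an alkylcuprate displaces bromide by SN2, and esters are tolerated. It should give pentacosyl 3-[4-(tert-butyldimethylsilyloxy)phenyl]propanoate F5. TBAF buffered with AcOH in THF at 0 °C would then free the phenol and give 7.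

3. Step 1, unselective or incomplete esterification. On prolonged heating with acid, phloretic acid may self-condense through its phenol to oligoesters, or the bromo alcohol may etherify, leaving the conversion incomplete. The fallback forms the ester by carboxylate O-alkylation instead of acylation. It sets out from 1 and comes back to the route at 3. Acid 1 would be treated with KHCO3 and an excess (4 equiv) of 1,12-dibromododecane (BrCCCCCCCCCCCCBr) in DMF at 40 °C. Bicarbonate deprotonates only the carboxylic acid and not the phenol, and the excess dibromide suppresses the bis-ester, so 12-bromododecyl 3-(4-hydroxyphenyl)propanoate 3 should form directly. No compound outside the compound list is made (F0).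

Further compounds
F1 | step 2 | tridec-12-en-1-yl 3-(4-hydroxyphenyl)propanoate | C=CCCCCCCCCCCCOC(=O)CCc1ccc(O)cc1
F2 | step 2 | (E)-pentacos-12-en-1-yl 3-(4-hydroxyphenyl)propanoate (expected together with its Z isomer) | CCCCCCCCCCCC/C=C/CCCCCCCCCCCOC(=O)CCc1ccc(O)cc1
F3 | step 2 | 12-bromododecyl 3-[4-(tert-butyldimethylsilyloxy)phenyl]propanoate | BrCCCCCCCCCCCCOC(=O)CCc1ccc(O[Si](C)(C)C(C)(C)C)cc1
F4 | step 2 | tridecylmagnesium bromide | CCCCCCCCCCCCC[Mg]Br
F5 | step 2 | pentacosyl 3-[4-(tert-butyldimethylsilyloxy)phenyl]propanoate | CCCCCCCCCCCCCCCCCCCCCCCCCOC(=O)CCc1ccc(O[Si](C)(C)C(C)(C)C)cc1
F0 | step 1 | none | none
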